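**Strategy.** Everything rests on cutting ring C at O1–C8a, C4–C4a and O1–C2, so that the fully substituted ring A enters as an aryne and C2, C3, C4 and ring B as an arylpropiolic acid. The feature exploited is the pair of neighbouring ring A carbons C8a and C4a, which lie between the C8 prenyl group and the C5 oxygen: as a polarised aryne they take up the carboxylate oxygen at C8a, transfer the acyl carbon C4 to C4a, and the liberated phenoxide closes the pyranone at C2, all in one flask. The precursor is a hexasubstituted ortho-silylaryl triflate bearing both prenyl groups and two MOM ethers. C3 hydroxylation and MOM cleavage complete the route.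

Key step: step 8

Remark: the target has no stereocentre, so no step has to set or preserve configuration; all three phenols are carried as MOM ethers so that one final operation unmasks them.

**Step 1**
Reactants: 1 phloroglucinol; 2 prenyl bromide (2.1 equiv)
Product: 3 2,4-diprenylphloroglucinol
Conditions: KOH (aq, 10%), 0 °C → rt
Reagents that add atoms: none
Why: Phenoxide C-alkylation, in which the water-solvated phloroglucinol anion reacts with the allylic bromide at carbon, so two equivalents of bromide should give the 2,4-di-C-prenyl triol as the main separable product, with the monoprenyl compound recyclable.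

**Step 2**
Reactants: 3 2,4-diprenylphloroglucinol
Product: 4 3,5-dihydroxy-2,4-diprenylphenyl N-isopropylcarbamate
Conditions: iPrNCO (1.0 equiv), Et3N (0.2 equiv), THF, 0 °C → rt
Reagents that add atoms: isopropyl isocyanate, CC(C)N=C=O
Why: Base-catalysed addition of a phenol to an isocyanate (carbamoylation), where the hydroxyl between the two prenyl groups is shielded and one equivalent of isocyanate should therefore acylate one of the two equivalent outer hydroxyls, leaving unreacted triol and bis-carbamate separable and recyclable.

**Step 3**
Reactants: 4 3,5-dihydroxy-2,4-diprenylphenyl N-isopropylcarbamate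
Product: 5 3,5-bis(methoxymethoxy)-2,4-diprenylphenyl N-isopropylcarbamate
Conditions: MOMCl (excess), iPr2NEt, CH2Cl2, 0 °C → rt
Reagents that add atoms: chloromethyl methyl ether, COCCl
Why: O-Alkylation of phenols with an α-chloro ether under amine base (MOM protection), in which the mild base leaves the N–H carbamate intact and excess reagent forces the hindered phenol between the prenyl groups.

**Step 4**
Reactants: 5 3,5-bis(methoxymethoxy)-2,4-diprenylphenyl N-isopropylcarbamate
Product: 8 3,5-bis(methoxymethoxy)-2,4-diprenyl-6-(trimethylsilyl)phenyl N-isopropylcarbamate, via N-silyl carbamate 6 (not isolated), via N-silyl C-silyl carbamate 7 (not isolated)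
Conditions: TBSOTf (1.05 equiv), TMEDA, Et2O, 0 °C; n-BuLi, TMEDA, −78 °C; TMSCl, −78 °C → rt; cold dilute aq NaHSO4 work-up
Reagents that add atoms: chlorotrimethylsilane, C[Si](C)(C)Cl
Why: Directed ortho-metalation, in which the carbamate N–H is first masked by transient silylation (one equivalent of the bulky silyl triflate is consumed by the carbamate before it can activate the MOM acetals), the only ring hydrogen, flanked by the carbamate and a MOM ether, is then removed at −78 °C faster than the prenyl CH2 hydrogens, the aryllithium is silylated, and the N-silyl group is lost on work-up.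

**Step 5**
Reactants: 8 3,5-bis(methoxymethoxy)-2,4-diprenyl-6-(trimethylsilyl)phenyl N-isopropylcarbamate
Product: 10 3,5-bis(methoxymethoxy)-4,6-diprenyl-2-(trimethylsilyl)phenyl triflate, via silylphenol 9 (not isolated)
Conditions: DBU, Et2NH, MeCN, 40 °C; then PhNTf2, rt
Reagents that add atoms: N-phenylbis(trifluoromethanesulfonimide), O=S(=O)(N(c1ccccc1)S(=O)(=O)C(F)(F)F)C(F)(F)F
Why: E1cB cleavage of the N-monoalkyl carbamate (the expelled isopropyl isocyanate is trapped by Et2NH) frees the phenoxide, which is sulfonylated in the same flask by the mild triflyl donor, so the protodesilylation-prone silylphenol is never isolated.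

**Step 6**
Reactants: 11 4-iodophenol
Product: 12 1-iodo-4-(methoxymethoxy)benzene
Conditions: MOMCl, iPr2NEt, CH2Cl2, 0 °C → rt
Reagents that add atoms: chloromethyl methyl ether, COCCl
Why: Routine MOM protection of an unhindered phenol by O-alkylation under amine base.

**Step 7**
Reactants: 12 1-iodo-4-(methoxymethoxy)benzene; 13 propiolic acid
Product: 14 3-[4-(methoxymethoxy)phenyl]propiolic acid
Conditions: Pd(PPh3)4 (2.5 mol %), DBU (2.4 equiv), DMSO, 35 °C; then cold dilute aq citric acid to about pH 3
Reagents that add atoms: none
Why: Copper-free Sonogashira coupling, with oxidative addition of the aryl iodide to zerovalent palladium and coupling of the DBU propiolate near room temperature, where decarboxylation of the product acid does not yet set in.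

**Step 8**
Reactants: 10 3,5-bis(methoxymethoxy)-4,6-diprenyl-2-(trimethylsilyl)phenyl triflate (1.3 equiv); 14 3-[4-(methoxymethoxy)phenyl]propiolic acid
Product: 17 5,7,4'-tris-O-(methoxymethyl)-6,8-diprenylapigenin, via aryne 15 (not isolated), via hydroxyaryl ynone 16 (not isolated)
Conditions: CsF (4 equiv), THF, 125 °C (sealed tube)
Reagents that add atoms: none
Why: Fluoride attacks silicon and expels triflate to give aryne 15; the cesium carboxylate of 14 bonds through oxygen to C8a, the aryl anion at C4a closes on the ester carbonyl, and the strained four-membered alkoxide opens to the ortho-acyl phenoxide 16, a net insertion of the aryne into the C–O bond of the acid. The closest known reaction type is the fluoride-mediated intermolecular C–O addition of carboxylic acids to arynes, which with arylpropiolic acids is known to run on to flavones. Ring C then closes by 6-endo-dig oxa-Michael addition of the phenoxide oxygen to C2 of the ynone. No stereocentre is formed. The selectivity needed is regiochemical: σ-withdrawal by the MOM-oxygen at C5 widens the internal ring angle at C8a, making that carbon the electrophilic terminus, and stabilises the incipient carbanion at the adjacent C4a, which outweighs the small opposing bias of the C8 prenyl group. Excess CsF keeps the acid as its carboxylate, so that acyl transfer to the aryl anion should outrun its protonation, and soft conjugate addition under thermal conditions favours the six-membered over the five-membered (aurone) closure.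

**Step 9**
Reactants: 17 5,7,4'-tris-O-(methoxymethyl)-6,8-diprenylapigenin
Product: 19 5,7,4'-tris-O-(methoxymethyl)-6,8-diprenylkaempferol, via C3 boronate 18 (not isolated)
Conditions: LiN(iPr)2, THF, −78 °C; B(OMe)3, −78 °C → 0 °C; AcOH, 30% aq H2O2, 0 °C → rt
Reagents that add atoms: hydrogen peroxide, OO
Why: Carbonyl-assisted lithiation of the flavone at C3 by the amide base, borylation and oxidative 1,2-migration from boron to oxygen with hydrogen peroxide (the standard flavone-to-flavonol sequence), under which the isolated trisubstituted alkenes and the MOM ethers should remain untouched.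

**Step 10**
Reactants: 19 5,7,4'-tris-O-(methoxymethyl)-6,8-diprenylkaempferol
Product: 20 6,8-diprenylkaempferol
Conditions: 3 M aq HCl, MeOH, rt → 45 °C, stopped at full conversion
Reagents that add atoms: none
Why: Acid-catalysed acetal exchange of the three aryl MOM ethers with methanol, run at moderate temperature so that acetal cleavage should stay faster than protonation of the prenyl double bonds.

**Compound list**

1 | phloroglucinol (benzene-1,3,5-triol) | Oc1cc(O)cc(O)c1 | starting material
2 | prenyl bromide (1-bromo-3-methylbut-2-ene) | CC(C)=CCBr | starting material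
3 | 2,4-diprenylphloroglucinol [2,4-bis(3-methylbut-2-enyl)benzene-1,3,5-triol] | CC(C)=CCc1c(O)cc(O)c(CC=C(C)C)c1O | intermediate
4 | 3,5-dihydroxy-2,4-diprenylphenyl N-isopropylcarbamate | CC(C)NC(=O)Oc1cc(O)c(CC=C(C)C)c(O)c1CC=C(C)C | intermediate
5 | 3,5-bis(methoxymethoxy)-2,4-diprenylphenyl N-isopropylcarbamate | CC(C)NC(=O)Oc1cc(OCOC)c(CC=C(C)C)c(OCOC)c1CC=C(C)C | intermediate
6 | N-(tert-butyldimethylsilyl) derivative of carbamate 5 (formed in the flask) | CC(C)N(C(=O)Oc1cc(OCOC)c(CC=C(C)C)c(OCOC)c1CC=C(C)C)[Si](C)(C)C(C)(C)C | intermediate
7 | N-(tert-butyldimethylsilyl)-6-(trimethylsilyl) derivative of carbamate 5 (formed in the flask) | CC(C)N(C(=O)Oc1c([Si](C)(C)C)c(OCOC)c(CC=C(C)C)c(OCOC)c1CC=C(C)C)[Si](C)(C)C(C)(C)C | intermediate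
8 | 3,5-bis(methoxymethoxy)-2,4-diprenyl-6-(trimethylsilyl)phenyl N-isopropylcarbamate | CC(C)NC(=O)Oc1c([Si](C)(C)C)c(OCOC)c(CC=C(C)C)c(OCOC)c1CC=C(C)C | intermediate
9 | 3,5-bis(methoxymethoxy)-2,4-diprenyl-6-(trimethylsilyl)phenol (formed in the flask) | CC(C)=CCc1c(OCOC)c(CC=C(C)C)c(O)c([Si](C)(C)C)c1OCOC | intermediate
10 | 3,5-bis(methoxymethoxy)-4,6-diprenyl-2-(trimethylsilyl)phenyl triflate | CC(C)=CCc1c(OCOC)c(CC=C(C)C)c(OS(=O)(=O)C(F)(F)F)c([Si](C)(C)C)c1OCOC | intermediate
11 | 4-iodophenol | Oc1ccc(I)cc1 | starting material
12 | 1-iodo-4-(methoxymethoxy)benzene | COCOc1ccc(I)cc1 | intermediate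
13 | propiolic acid | C#CC(=O)O | starting material
14 | 3-[4-(methoxymethoxy)phenyl]propiolic acid | COCOc1ccc(C#CC(=O)O)cc1 | intermediate
15 | 3,5-bis(methoxymethoxy)-4,6-diprenyl-1,2-didehydrobenzene (aryne, formed in the flask) | C1#CC(OCOC)=C(CC=C(C)C)C(OCOC)=C1CC=C(C)C | intermediate
16 | 1-[2-hydroxy-4,6-bis(methoxymethoxy)-3,5-diprenylphenyl]-3-[4-(methoxymethoxy)phenyl]prop-2-yn-1-one (present as its cesium phenoxide in the flask) | COCOc1ccc(C#CC(=O)c2c(O)c(CC=C(C)C)c(OCOC)c(CC=C(C)C)c2OCOC)cc1 | intermediate
17 | 5,7,4'-tris-O-(methoxymethyl)-6,8-diprenylapigenin | CC(C)=CCc1c(OCOC)c(CC=C(C)C)c2oc(-c3ccc(OCOC)cc3)cc(=O)c2c1OCOC | intermediate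
18 | dimethyl C3-boronate of flavone 17 (formed in the flask) | CC(C)=CCc1c(OCOC)c(CC=C(C)C)c2oc(-c3ccc(OCOC)cc3)c(B(OC)OC)c(=O)c2c1OCOC | intermediate
19 | 5,7,4'-tris-O-(methoxymethyl)-6,8-diprenylkaempferol | CC(C)=CCc1c(OCOC)c(CC=C(C)C)c2oc(-c3ccc(OCOC)cc3)c(O)c(=O)c2c1OCOC | intermediate
20 | 6,8-diprenylkaempferol (achiral) | CC(C)=CCc1c(O)c(CC=C(C)C)c2oc(-c3ccc(O)cc3)c(O)c(=O)c2c1O | target

**Step count**

Total step count: 10. Longest linear sequence: 8 steps (steps 1 to 5, then 8, 9 and 10); steps 6 and 7 form the two-step side branch to acid 14.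

**Steps most likely to fail**

Step 8. Addition of the carboxylate at C8a may be slowed by the neighbouring prenyl group, so that the aryne is consumed in other ways. These are attack at C4a leading to the isomeric flavone, protonation of the aryl anion before acyl transfer so that only the aryl ester forms, or ene-type reaction with prenyl double bonds. The fallback forms the C4–C4a bond by polar acylation and closes ring C afterwards, so that O1 comes from the phloroglucinol oxygen. It sets out from carbamate 5 and acid 14.
- Acid 14 is converted into its N-methoxy-N-methylamide F1 (MeNHOMe·HCl, EDC·HCl, iPr2NEt, CH2Cl2).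
- Carbamate 5 is N-silylated and lithiated as in step 4 (through 6), and the aryllithium is acylated with F1 at −78 °C to give the N-silylated ynone carbamate F2.
- F2 loses its N-silyl group on work-up to give the ynone carbamate F3.
- DBU and Et2NH in MeCN at 40 °C then cleave the carbamate and deliver the phenoxide of 16, where the fallback rejoins the route. Compound 16 should close to 17 in the same flask, since secondary amines are known to steer such ynone closures to the six-membered ring.

Step 1. The alkylation may stop at the monoprenyl stage or run on to the triprenyl stage, may go to oxygen, or may dearomatise the ring by geminal dialkylation, leaving little of the 2,4-isomer after separation. The fallback installs the prenyl groups one at a time by directed metalation. It sets out from 1 and 2.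
- Exhaustive protection (MOMCl, NaH, DMF) gives 1,3,5-tris(methoxymethoxy)benzene F4.
- Lithiation between two MOM ethers (n-BuLi, THF, 0 °C), transmetalation with CuI and alkylation with 2 give the monoprenyl compound F5.
- Repetition at one of the two equivalent remaining ring positions gives the diprenyl compound F6.
- Methanolysis of the acetals (HCl, MeOH, rt) returns to the route at 3.

Step 10. Protonation of a prenyl double bond may compete with acetal cleavage, and the tertiary cation may be captured by a neighbouring free phenol at C5 or C7, closing a dimethylchroman ring. The fallback avoids protic acid by exchanging the acetals for silyl ethers. It sets out from 19.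
- TMSOTf and 2,2'-bipyridyl in MeCN at 0 °C convert the aryl MOM ethers, and the free C3 hydroxyl, into the tetrakis(trimethylsilyl) ether F7.
- Addition of water at neutral pH hydrolyses the aryl silyl ethers and returns to the route at target 20.

**Further compounds**

F1 | step 8 | N-methoxy-N-methyl-3-[4-(methoxymethoxy)phenyl]propiolamide | COCOc1ccc(C#CC(=O)N(C)OC)cc1
F2 | step 8 | N-(tert-butyldimethylsilyl) derivative of ynone carbamate F3 | CC(C)N(C(=O)Oc1c(C(=O)C#Cc2ccc(OCOC)cc2)c(OCOC)c(CC=C(C)C)c(OCOC)c1CC=C(C)C)[Si](C)(C)C(C)(C)C
F3 | step 8 | 3,5-bis(methoxymethoxy)-2-{3-[4-(methoxymethoxy)phenyl]propioloyl}-4,6-diprenylphenyl N-isopropylcarbamate | CC(C)NC(=O)Oc1c(C(=O)C#Cc2ccc(OCOC)cc2)c(OCOC)c(CC=C(C)C)c(OCOC)c1CC=C(C)C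
F4 | step 1 | 1,3,5-tris(methoxymethoxy)benzene | COCOc1cc(OCOC)cc(OCOC)c1
F5 | step 1 | 1,3,5-tris(methoxymethoxy)-2-(3-methylbut-2-enyl)benzene | COCOc1cc(OCOC)c(CC=C(C)C)c(OCOC)c1
F6 | step 1 | 1,3,5-tris(methoxymethoxy)-2,4-bis(3-methylbut-2-enyl)benzene | COCOc1cc(OCOC)c(CC=C(C)C)c(OCOC)c1CC=C(C)C
F7 | step 10 | 3,5,7,4'-tetrakis-O-(trimethylsilyl)-6,8-diprenylkaempferol | C[Si](C)(C)Oc1ccc(-c2oc3c(CC=C(C)C)c(O[Si](C)(C)C)c(CC=C(C)C)c(O[Si](C)(C)C)c3c(=O)c2O[Si](C)(C)C)cc1
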